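Start with the reagent. I follow green from its first instants to its end, and hold the other flasks against it.

common to all: left-handed substrate 0.40 M; right-handed substrate 0.40 M
- epsilon: reagent 0.44 M; catalyst 1.1 mM; added ligand 2.1 mM; run made earlier
- eta: reagent 0.44 M; catalyst 3.1 mM; added ligand 2.1 mM; run made earlier
- theta: reagent 0.78 M; catalyst 0.80 mM; added ligand 2.1 mM; run made earlier
- blue: reagent 0.800 M; catalyst 2.5 mM; added ligand 2.1 mM; time 1.0 h
- violet: reagent 0.800 M; catalyst 0.80 mM; added ligand 3.0 mM; time 1.0 h
- green: reagent 0.440 M; catalyst 0.80 mM; added ligand 2.1 mM; time 1.0 h
- red: reagent 1.20 M; catalyst 0.80 mM; added ligand 0.80 mM; time 1.0 h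

| run | time / min | left-handed product / % | right-handed product / % |
|---|---|---|---|
| epsilon | 4.00 | 27.2 | 12.2 |
| epsilon | 10.0 | 33.6 | 15.7 |
| epsilon | 20.0 | 34.1 | 18.2 |
| epsilon | 30.0 | 34.3 | 17.6 |
| eta | 2.50 | 31.6 | 16.5 |
| eta | 6.00 | 35.4 | 17.2 |
| eta | 12.0 | 34.9 | 19.6 |
| eta | 30.0 | 35.8 | 18.6 |
| theta | 4.00 | 35.6 | 17.8 |
| theta | 10.0 | 41.5 | 23.0 |
| theta | 20.0 | 43.3 | 28.4 |
| theta | 30.0 | 44.2 | 30.2 |

(scatter of a reading: 1 percentage point)

- catalyst is single-handed; left-handed substrate and right-handed substrate are mirror images of each other, charged as a racemate, each of them at the stated concentration
- no earlier run changes the charge of added ligand; that part of a forecast is a guess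

* the flasks by excess of left-handed product over right-handed product, highest first, at 1.0 h (blue / violet / green / red)
* the same order at 3.0 min (blue / violet / green / red)
* the excess of left-handed product over right-handed product of the flask you put first, at 1.0 h
* the excess of left-handed product over right-handed product of the flask you put last, at 1.0 h

For green, the reagent charged over both substrates charged is 55.0 %; I call this the reagent share. Excess I take as left-handed product minus right-handed product, over their sum. The balance is short: reagent left, as a fraction of both substrates, is the share minus the two products.

The epsilon run has a share of 55.0 %. At its last reading its products read 51.9 % together, and those of the eta run read 54.4 %, though eta has 2.82 times the catalyst. So I read one reagent per product, and in both runs the reagent is the limiting reagent.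

Now green in slow motion. In the first instants left-handed product forms faster: epsilon's first reading shows 27.2 % against 12.2 %, an excess of 38.1 %. In the middle, left-handed substrate thins sooner, right-handed product gains, and the excess sinks. By its last reading the balance leaves epsilon about 3.1 percentage points of reagent, and its product readings lie flat within their scatter. Green has 0.727 of epsilon's catalyst, and epsilon's readings were flat by 20.0 min, so 1.0 h looks long enough for green to reach that flat stretch. I put green first, at the 32.2 % read from epsilon's last reading.

Violet and blue have a share of 100 %, and red 150 %. Theta has a larger share than epsilon, 97.5 %: its right-handed product is still rising at its last reading, and its excess there reads 18.8 %. Blue has 3.12 times violet's catalyst and less added ligand, so I expect blue to go further. Red has the largest share of the four, so I expect reagent to stay in surplus there, and I put red last; its added ligand is a guess. My order at 1.0 h is green, violet, blue, red. At 3.0 min I rank by catalyst times reagent, leaving added ligand aside: blue ahead of red and red ahead of violet. Among these four I expect the flask further along to show less excess.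

The forecast gives green > violet > blue > red at 1.0 h and green > violet > red > blue at 3.0 min, with 30 % for the first, a little under my figure, and 5 % for the last, its ground for green being “reagent-limited at about 53%, so excess stays near 30%”.

The flasks give green > violet > blue > red at 1.0 h and green > violet > red > blue at 3.0 min, with green at 30.2 % and red at 0.659 %.

    reagent + catalyst + left-handed substrate → catalyst + left-handed product (k = 15.0 M⁻² s⁻¹)
    reagent + catalyst + right-handed substrate → catalyst + right-handed product (k = 6.00 M⁻² s⁻¹)
    catalyst + added ligand ⇌ idle complex (K = 5800 M⁻¹, k = 1.20 M⁻¹ s⁻¹)

Green at 1.0 h keeps 5.92 % of its own reagent, so its share puts 51.7 % of the charge into product, and the two products stand at 33.7 % and 18.1 %. A neighbour of green with a share of 93.8 % keeps 17.2 % of its reagent and holds 77.7 % as product. At 1.0 h the excess of that neighbour stands below violet's: 18.3 % against 20.0 %.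

The numbers in the tables were generated by integration from invented constants; noise was put on by code.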